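## Structural features

The target is a 3,3''-biflavanone: two 2-aryl-chroman-4-one units joined by one C3–C3'' single bond. Unit 1 is 5-hydroxy-7-methoxy-2-(4-methoxyphenyl)chroman-4-one and unit 2 is 5,7-dihydroxy-2-(4-hydroxyphenyl)chroman-4-one, so the molecule is a true heterodimer that differs in both ring A and ring B methylation. The four stereocentres C2–C3–C3''–C2'' are contiguous and read (2R,3S,2''R,3''S); each ring C is 2,3-trans and both halves have the same absolute sense. The central bond joins two tertiary carbons, each α to an aryl ketone and each flanked by an aryl-bearing O-benzylic carbon, so it is a congested 2,3-disubstituted 1,4-diketone. Fragile points: C3 and C3'' epimerise by enolisation, C2 and C2'' can be lost by base-induced retro-oxa-Michael opening to 2'-hydroxychalcones or by benzylic ionisation in strong acid, and two methyl ethers must survive next to four free phenols. The real difficulty is to make the hindered C3–C3'' linkage between two different units with control of all four centres and of absolute configuration without passing through flavanone enolates. The feature exploited is the sequence C4(=O)–C3–C3''–C4''(=O), in which each carbonyl carbon sits on a ring A whose ortho oxygen is bonded to C2 or C2''. C3–C3'' can therefore be bought as the triple bond of a but-2-yne-1,4-diol, and both C4–C3 bonds can be made by acyl-anion additions from salicylaldehyde-type ethers, closing both rings C.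

## Logic of the disconnections

20 from 19: the four O–CH2Ph bonds are cut. Benzyl is chosen because its removal is neutral and leaves the two methyl ethers and the epimerisable centres alone. The forward step must not open the benzylic C2–O1 bonds.

19 from 17 (key): the C4–C3 and C4''–C3'' bonds are cut, opening both rings C and turning C3–C3'' back into an alkyne. Two rings, two C–C bonds and two stereocentres disappear, and the heterodimer problem vanishes because 17 is assembled stepwise from four different arenes. The forward step must add each formyl C–H across the same triple bond, once at each alkyne carbon, and leave C2 and C2'' untouched so that they can direct C3 and C3''.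

17 from 15: the two formyl groups are exchanged for nitriles. Nitriles activate the SNAr reactions and are inert to the zinc acetylide chemistry that builds the chain. The forward step is one double partial reduction.

15 from 10 and 14: the aryl C8a''–O1'' bond is cut. Making the ether at the arene carbon keeps the carbinol C–O bond intact, so C2'' is transferred with retention. The forward step needs a fluoride ortho to the nitrile and a base that does not touch the propargylic C–H bonds.

10 from 8 and 9: the C2''–C3'' bond is cut between the carbinol carbon and the alkyne. This sets C2'' by catalyst control and joins the two halves. The forward step needs a terminal alkyne that tolerates a zinc acetylide.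

8 from 4 and 7: the aryl C8a–O1 bond is cut, for the same reason as in 15; the demand is the same.

4 from 3, and 3 from 1 and 2: the C2–C3 bond is cut. A two-carbon alkyne unit is added to 1 enantioselectively and then unmasked.

7 from 5 and 6; 14 from 13 and 6; 13 from 11 and 12: O–benzyl and aryl C–O bonds are cut. Both ring A electrophiles come from symmetrical 2,6-difluorobenzonitriles, so no regiochemical question arises.

## Other disconnections considered

Alternative 1: cut C3–C3'' between two preformed flavanones A1 and A2 and join them by oxidative coupling at C3 and C3'' after double deprotonation (the first idea that comes to mind). Each monomer would need its own asymmetric synthesis. Deprotonated flavanones open by E1cB to chalcone phenoxides, which puts C2 at risk. Two similar ketones give statistical homo- and heterodimers unless a tether is added and removed. The chosen plan never forms a flavanone enolate with a strong base and has no cross-selectivity problem.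

Alternative 2: cut both O1–C2 bonds and close both rings by a double oxa-Michael cascade of the bis-chalcone A3. This makes two rings at once but sets all four centres in reversible additions with no handle for absolute configuration and no bias between the C2-symmetric-type and meso-type series. The unsymmetrical A3 would need a regiocontrolled double condensation of an unsymmetrical 1,4-diketone with two different aldehydes. The chosen plan fixes C2 and C2'' by two catalytic alkynylations before the rings exist.

Alternative 3: reach the target by dearomatising reduction of both pyranone C2=C3 bonds of the 3,3''-biflavone A4, itself made by biaryl-type coupling of two 3-functionalised flavones. The two tetrasubstituted, mutually shielding double bonds are poor substrates for asymmetric hydrogenation. Syn addition would give 2,3-cis rings that need epimerisation, and the ketones compete for reduction. The chosen plan installs the hydrogens at C3 and C3'' by proton transfer rather than by hydrogenation of a hindered alkene.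

Key step: step 10

Remark: the SMILES is read as the (2R,3S,2''R,3''S) isomer with both rings C 2,3-trans. 5 and 11 are taken as commercial. The ProPhenol antipode used is the one whose zinc complex adds the alkynyl group to the Re face of the aldehyde, to be confirmed on 3.

## Steps

Step 1
Reactants: 1 4-methoxybenzaldehyde; 2 ethynyltrimethylsilane
Product: 3 (1S)-1-(4-methoxyphenyl)-3-(trimethylsilyl)prop-2-yn-1-ol
Conditions: Me2Zn, ProPhenol (10 mol %, Re-face-selective antipode), Ph3PO (20 mol %), toluene, 0 °C; aq. NH4Cl
Reagents that add atoms: none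
Why: Catalytic enantioselective alkynylation of an aldehyde: the zinc acetylide from 2 and Me2Zn is delivered to the Re face of 1 in the dinuclear zinc–ProPhenol pocket, which sets the future C2 as the (S)-carbinol (alkynyl outranks aryl here). Methyl transfer from Me2Zn is slow and should not compete.

Step 2
Reactants: 3 (1S)-1-(4-methoxyphenyl)-3-(trimethylsilyl)prop-2-yn-1-ol
Product: 4 (1R)-1-(4-methoxyphenyl)prop-2-yn-1-ol
Conditions: K2CO3 (0.2 equiv), MeOH, 0 °C to rt
Reagents that add atoms: none
Why: Methanolysis of the C(sp)–Si bond under catalytic carbonate. The carbinol centre is not involved; only its descriptor changes to R because the terminal ethynyl group ranks below the aryl group.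

Step 3
Reactants: 5 2,6-difluoro-4-methoxybenzonitrile; 6 benzyl alcohol
Product: 7 2-(benzyloxy)-6-fluoro-4-methoxybenzonitrile
Conditions: NaH (1.0 equiv), THF, 0 °C to rt
Reagents that add atoms: none
Why: Nucleophilic aromatic substitution (SNAr) of one of two equivalent fluorides activated by the ortho nitrile. The first alkoxy group makes the ring less electrophilic, so one equivalent of alkoxide should stop at monosubstitution.

Step 4
Reactants: 4 (1R)-1-(4-methoxyphenyl)prop-2-yn-1-ol; 7 2-(benzyloxy)-6-fluoro-4-methoxybenzonitrile
Product: 8 2-(benzyloxy)-4-methoxy-6-{[(1R)-1-(4-methoxyphenyl)prop-2-yn-1-yl]oxy}benzonitrile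
Conditions: KN(SiMe3)2 (1.0 equiv), THF/DMF, −20 °C to 0 °C
Reagents that add atoms: none
Why: SNAr of the remaining fluoride of 7 by the potassium alkoxide of 4. The carbinol C–O bond is not broken, so the configuration is retained. One equivalent of base at low temperature should leave the alkyne C–H and the new propargylic C–H untouched.

Step 5
Reactants: 8 2-(benzyloxy)-4-methoxy-6-{[(1R)-1-(4-methoxyphenyl)prop-2-yn-1-yl]oxy}benzonitrile; 9 4-(benzyloxy)benzaldehyde
Product: 10 2-(benzyloxy)-6-{[(1S,4S)-4-[4-(benzyloxy)phenyl]-4-hydroxy-1-(4-methoxyphenyl)but-2-yn-1-yl]oxy}-4-methoxybenzonitrile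
Conditions: Me2Zn, ProPhenol (20 mol %, same antipode as in step 1), Ph3PO (40 mol %), toluene, 4 °C; aq. NH4Cl
Reagents that add atoms: none
Why: Second ProPhenol/zinc alkynylation, now with the functionalised terminal alkyne 8, adds to the Re face of 9 and sets the future C2'' under catalyst control. The existing centre lies across a linear alkyne and should have no influence. The minor (1S,4R) diastereomer arising from residual enantiomers is removed by chromatography, which should raise the optical purity of 10.

Step 6
Reactants: 11 2,6-difluoro-4-hydroxybenzonitrile; 12 benzyl bromide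
Product: 13 4-(benzyloxy)-2,6-difluorobenzonitrile
Conditions: K2CO3, DMF, rt to 50 °C
Reagents that add atoms: none
Why: Williamson O-benzylation of an acidic phenol. The phenoxide is too weak a nucleophile to displace the ring fluorides under these conditions.

Step 7
Reactants: 13 4-(benzyloxy)-2,6-difluorobenzonitrile; 6 benzyl alcohol
Product: 14 2,4-bis(benzyloxy)-6-fluorobenzonitrile
Conditions: NaH (1.0 equiv), THF, 0 °C to rt
Reagents that add atoms: none
Why: SNAr monosubstitution of one of two equivalent ortho fluorides, as in step 3.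

Step 8
Reactants: 10 2-(benzyloxy)-6-{[(1S,4S)-4-[4-(benzyloxy)phenyl]-4-hydroxy-1-(4-methoxyphenyl)but-2-yn-1-yl]oxy}-4-methoxybenzonitrile; 14 2,4-bis(benzyloxy)-6-fluorobenzonitrile
Product: 15 2-(benzyloxy)-6-{[(1S,4S)-4-[3,5-bis(benzyloxy)-2-cyanophenoxy]-4-[4-(benzyloxy)phenyl]-1-(4-methoxyphenyl)but-2-yn-1-yl]oxy}-4-methoxybenzonitrile
Conditions: KN(SiMe3)2 (1.0 equiv), THF/DMF, −20 °C to 0 °C
Reagents that add atoms: none
Why: SNAr etherification as in step 4, with retention at the carbinol carbon. The hydroxyl is far more acidic than the propargylic C–H of the existing ether, so one equivalent of base should give only the alkoxide.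

Step 9
Reactants: 15 2-(benzyloxy)-6-{[(1S,4S)-4-[3,5-bis(benzyloxy)-2-cyanophenoxy]-4-[4-(benzyloxy)phenyl]-1-(4-methoxyphenyl)but-2-yn-1-yl]oxy}-4-methoxybenzonitrile
Product: 17 2-(benzyloxy)-6-{[(1S,4S)-4-[3,5-bis(benzyloxy)-2-formylphenoxy]-4-[4-(benzyloxy)phenyl]-1-(4-methoxyphenyl)but-2-yn-1-yl]oxy}-4-methoxybenzaldehyde, via bis-aldimine 16 (not isolated)
Conditions: i-Bu2AlH (3 equiv), CH2Cl2, −78 °C to −40 °C; cold 1 M HCl, 0 °C, brief
Reagents that add atoms: water, O
Why: Partial reduction of both nitriles by i-Bu2AlH to N-aluminated aldimines that are stable at low temperature and hydrolyse on cold acidic work-up. The internal alkyne and the aryl and benzyl ethers are inert to the hydride at −78 °C.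

Step 10
Reactants: 17 2-(benzyloxy)-6-{[(1S,4S)-4-[3,5-bis(benzyloxy)-2-formylphenoxy]-4-[4-(benzyloxy)phenyl]-1-(4-methoxyphenyl)but-2-yn-1-yl]oxy}-4-methoxybenzaldehyde
Product: 19 (2R,3S)-5-(benzyloxy)-3-{(2R,3S)-5,7-bis(benzyloxy)-2-[4-(benzyloxy)phenyl]-4-oxo-3,4-dihydro-2H-chromen-3-yl}-7-methoxy-2-(4-methoxyphenyl)-2,3-dihydro-4H-chromen-4-one, via enone aldehyde 18 (not isolated)
Conditions: 3-mesityl-5,6,7,8-tetrahydro-4H-cyclohepta[d]thiazol-3-ium perchlorate (20 mol %), K2CO3 (40 mol %), THF, 70 °C
Reagents that add atoms: none
Why: The carbene adds to one aldehyde of 17 to give a Breslow intermediate, which adds to the proximal alkyne carbon in a concerted but asynchronous, Conia-ene-like syn hydroacylation (6-exo-dig, forming C4–C3) while its O–H proton goes to the distal carbon, so no free vinyl anion that could expel the neighbouring aryloxide is formed; loss of the carbene gives the 3-ylidene-chroman-4-one 18. The second aldehyde, now tethered as in the classical salicylaldehyde Stetter substrates, forms its own Breslow intermediate and adds 6-exo-trig to the exocyclic β-carbon C3'' (forming C4''–C3''), and the resulting ring C enolate is protonated at C3. The closest known reaction type is the carbene-catalysed hydroacylation of O-propargyl salicylaldehydes followed by a Stetter reaction on the alkylidene chromanone, here with the Stetter step made intramolecular. Whichever aldehyde reacts first, both sequences converge on the same product, so no selectivity between the two formyl groups is needed. C2 and C2'' are untouched; C3'' is set in the C–C bond formation and C3 in the protonation, each under the control of its own neighbouring aryl-bearing carbon, and because both are α to a ketone the weak carbonate base should equilibrate them to the 2,3-trans diequatorial arrangement in each ring. Two R-configured C2 centres with a trans relationship in each ring define the (2R,3S,2''R,3''S) isomer uniquely, so no relative control between the two halves is required. The selectivities the step needs are 6-exo over 7-endo attack on the alkyne, secured by the tether length, and Stetter closure faster than base-mediated isomerisation of 18, secured by the strain-free intramolecular 6-exo-trig geometry and the substoichiometric weak base.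

Step 11
Reactants: 19 (2R,3S)-5-(benzyloxy)-3-{(2R,3S)-5,7-bis(benzyloxy)-2-[4-(benzyloxy)phenyl]-4-oxo-3,4-dihydro-2H-chromen-3-yl}-7-methoxy-2-(4-methoxyphenyl)-2,3-dihydro-4H-chromen-4-one
Product: 20 (2R,3S)-3-[(2R,3S)-5,7-dihydroxy-2-(4-hydroxyphenyl)-4-oxo-3,4-dihydro-2H-chromen-3-yl]-5-hydroxy-7-methoxy-2-(4-methoxyphenyl)-2,3-dihydro-4H-chromen-4-one
Conditions: H2 (1 atm), 10 % Pd/C, EtOAc/MeOH, rt
Reagents that add atoms: none
Why: Catalytic hydrogenolysis of the four benzyl ethers under neutral conditions. Methyl ethers, aryl ketones and the epimerisable C2/C3 centres should be unaffected, and the chelated 5-hydroxy groups that form stabilise the flavanone rings.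

## Compound list

1 | 4-methoxybenzaldehyde | COc1ccc(C=O)cc1 | starting material
2 | ethynyltrimethylsilane | C#C[Si](C)(C)C | starting material
3 | (1S)-1-(4-methoxyphenyl)-3-(trimethylsilyl)prop-2-yn-1-ol | COc1ccc([C@@H](C#C[Si](C)(C)C)O)cc1 | intermediate
4 | (1R)-1-(4-methoxyphenyl)prop-2-yn-1-ol | COc1ccc([C@@H](C#C)O)cc1 | intermediate
5 | 2,6-difluoro-4-methoxybenzonitrile | COc1cc(F)c(C#N)c(F)c1 | starting material
6 | benzyl alcohol | OCc1ccccc1 | starting material
7 | 2-(benzyloxy)-6-fluoro-4-methoxybenzonitrile | COc1cc(F)c(C#N)c(OCc2ccccc2)c1 | intermediate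
8 | 2-(benzyloxy)-4-methoxy-6-{[(1R)-1-(4-methoxyphenyl)prop-2-yn-1-yl]oxy}benzonitrile | COc1ccc([C@@H](C#C)Oc2cc(OC)cc(OCc3ccccc3)c2C#N)cc1 | intermediate
9 | 4-(benzyloxy)benzaldehyde | O=Cc1ccc(OCc2ccccc2)cc1 | starting material
10 | 2-(benzyloxy)-6-{[(1S,4S)-4-[4-(benzyloxy)phenyl]-4-hydroxy-1-(4-methoxyphenyl)but-2-yn-1-yl]oxy}-4-methoxybenzonitrile | COc1ccc([C@@H](C#C[C@@H](O)c2ccc(OCc3ccccc3)cc2)Oc2cc(OC)cc(OCc3ccccc3)c2C#N)cc1 | intermediate
11 | 2,6-difluoro-4-hydroxybenzonitrile | N#Cc1c(F)cc(O)cc1F | starting material
12 | benzyl bromide | BrCc1ccccc1 | starting material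
13 | 4-(benzyloxy)-2,6-difluorobenzonitrile | N#Cc1c(F)cc(OCc2ccccc2)cc1F | intermediate
14 | 2,4-bis(benzyloxy)-6-fluorobenzonitrile | N#Cc1c(F)cc(OCc2ccccc2)cc1OCc1ccccc1 | intermediate
15 | 2-(benzyloxy)-6-{[(1S,4S)-4-[3,5-bis(benzyloxy)-2-cyanophenoxy]-4-[4-(benzyloxy)phenyl]-1-(4-methoxyphenyl)but-2-yn-1-yl]oxy}-4-methoxybenzonitrile | COc1ccc([C@@H](C#C[C@@H](Oc2cc(OCc3ccccc3)cc(OCc3ccccc3)c2C#N)c2ccc(OCc3ccccc3)cc2)Oc2cc(OC)cc(OCc3ccccc3)c2C#N)cc1 | intermediate
16 | bis-aldimine of 17 (each CH=O of 17 present as CH=NH; (1S,4S) as in 15) | COc1ccc([C@@H](C#C[C@@H](Oc2cc(OCc3ccccc3)cc(OCc3ccccc3)c2C=N)c2ccc(OCc3ccccc3)cc2)Oc2cc(OC)cc(OCc3ccccc3)c2C=N)cc1 | intermediate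
17 | 2-(benzyloxy)-6-{[(1S,4S)-4-[3,5-bis(benzyloxy)-2-formylphenoxy]-4-[4-(benzyloxy)phenyl]-1-(4-methoxyphenyl)but-2-yn-1-yl]oxy}-4-methoxybenzaldehyde | COc1ccc([C@@H](C#C[C@@H](Oc2cc(OCc3ccccc3)cc(OCc3ccccc3)c2C=O)c2ccc(OCc3ccccc3)cc2)Oc2cc(OC)cc(OCc3ccccc3)c2C=O)cc1 | intermediate
18 | (2S,3E)-5-(benzyloxy)-3-{(2R)-2-[3,5-bis(benzyloxy)-2-formylphenoxy]-2-[4-(benzyloxy)phenyl]ethylidene}-7-methoxy-2-(4-methoxyphenyl)-2,3-dihydro-4H-chromen-4-one (drawn for the case in which the aldehyde on ring A of unit 1 reacts first; C4 carbonyl and vinylic hydrogen cis) | COc1ccc([C@@H]2Oc3cc(OC)cc(OCc4ccccc4)c3C(=O)/C2=C/[C@@H](Oc2cc(OCc3ccccc3)cc(OCc3ccccc3)c2C=O)c2ccc(OCc3ccccc3)cc2)cc1 | intermediate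
19 | (2R,3S)-5-(benzyloxy)-3-{(2R,3S)-5,7-bis(benzyloxy)-2-[4-(benzyloxy)phenyl]-4-oxo-3,4-dihydro-2H-chromen-3-yl}-7-methoxy-2-(4-methoxyphenyl)-2,3-dihydro-4H-chromen-4-one | COc1ccc([C@@H]2Oc3cc(OC)cc(OCc4ccccc4)c3C(=O)[C@H]2[C@@H]2C(=O)c3c(OCc4ccccc4)cc(OCc4ccccc4)cc3O[C@H]2c2ccc(OCc3ccccc3)cc2)cc1 | intermediate
20 | (2R,3S)-3-[(2R,3S)-5,7-dihydroxy-2-(4-hydroxyphenyl)-4-oxo-3,4-dihydro-2H-chromen-3-yl]-5-hydroxy-7-methoxy-2-(4-methoxyphenyl)-2,3-dihydro-4H-chromen-4-one | COc1ccc([C@@H]2Oc3cc(OC)cc(O)c3C(=O)[C@H]2[C@@H]2C(=O)c3c(O)cc(O)cc3O[C@H]2c2ccc(O)cc2)cc1 | target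

## Step count and least certain steps

Total step count: 11. Longest linear sequence: 8 steps (1, 2, 4, 5, 8, 9, 10, 11).

Step 10 (key step). The two formyl groups are di-ortho-oxygenated and electron-rich, so formation of the Breslow intermediates may be slow. If C–C bond formation runs ahead of proton transfer, the propargylic aryloxide next to the distal alkyne carbon can be expelled to give an allene. The enone 18 has acidic γ-hydrogens at C2'' and an allylic hydrogen at C2, so base-mediated isomerisation (loss of configuration there, or drift to a 3-alkylflavone) can compete with the Stetter closure. Equilibration at C3 and C3'' may also be incomplete. The fallback replaces acyl-anion catalysis by acyl radicals and needs no base. It sets out from 17: Pinnick oxidation (NaClO2, NaH2PO4, 2-methylbut-2-ene, t-BuOH/water) should give the dicarboxylic acid F1. Diphenyl diselenide and Bu3P should convert F1 into the bis(Se-phenyl) selenoester F2. Slow addition of Bu3SnH with AIBN in benzene at 80 °C should then generate each aroyl radical in turn: the first closes 6-exo-dig on the alkyne and the vinyl radical is reduced, the second closes 6-exo-trig on the resulting enone. Brief treatment with K2CO3 in THF would equilibrate C3 and C3'' to trans, and the fallback comes back to the route at 19.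

Step 8. The hindered secondary alkoxide may react slowly with the electron-rich fluoronitrile. Longer times or higher temperatures invite base-induced propargyl–allenyl isomerisation, which would erode the configuration at either propargylic carbon. The fallback forms the ether at carbon with inversion instead of at the arene with retention. It sets out from 8 and 14: step 5 run with the antipodal ProPhenol should give the (1S,4R) alcohol F3, and fluoride displacement on 14 with KOH in DMSO/water should give the phenol F4. Mitsunobu coupling of F3 and F4 (PPh3, DIAD, toluene, 0 °C) should invert the carbinol carbon and comes back to the route at 15.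

Step 5. The nitrile and the aryl ether oxygen of 8 may compete for the zinc centres, which could lower conversion or facial selectivity; the basic zinc species may also touch the activated propargylic C–H of 8. The fallback changes the order of assembly so that the alkynylation uses a simple silyl ether. It sets out from 4: TBSCl and imidazole should give the silyl ether F5. ProPhenol/Me2Zn alkynylation of 9 with F5 should give the monoprotected diol F6. SNAr of F6 with 14 (KN(SiMe3)2) should give the ether F7, and Bu4NF buffered with AcOH should free the alcohol F8. SNAr of F8 with 7 comes back to the route at 15.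

Step 11. Hydrogenolysis of the benzylic C2–O1 and C2''–O1'' bonds of the flavanone rings, especially next to the 4-methoxyphenyl group, could compete with O-debenzylation and open a ring C. The fallback is non-reductive: BCl3 with pentamethylbenzene as cation scavenger in CH2Cl2 at −78 °C sets out from 19 and should cleave the four benzyl ethers while leaving the two non-chelated methyl ethers, coming back at 20 without any new intermediate.

## Further compounds

F1 | step 10 | 2-(benzyloxy)-6-{[(1S,4S)-4-[3,5-bis(benzyloxy)-2-carboxyphenoxy]-4-[4-(benzyloxy)phenyl]-1-(4-methoxyphenyl)but-2-yn-1-yl]oxy}-4-methoxybenzoic acid | COc1ccc([C@@H](C#C[C@@H](Oc2cc(OCc3ccccc3)cc(OCc3ccccc3)c2C(=O)O)c2ccc(OCc3ccccc3)cc2)Oc2cc(OC)cc(OCc3ccccc3)c2C(=O)O)cc1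
F2 | step 10 | bis(Se-phenyl) selenoester of F1 | COc1ccc([C@@H](C#C[C@@H](Oc2cc(OCc3ccccc3)cc(OCc3ccccc3)c2C(=O)[Se]c2ccccc2)c2ccc(OCc3ccccc3)cc2)Oc2cc(OC)cc(OCc3ccccc3)c2C(=O)[Se]c2ccccc2)cc1
F3 | step 8 | 2-(benzyloxy)-6-{[(1S,4R)-4-[4-(benzyloxy)phenyl]-4-hydroxy-1-(4-methoxyphenyl)but-2-yn-1-yl]oxy}-4-methoxybenzonitrile | COc1ccc([C@@H](C#C[C@H](O)c2ccc(OCc3ccccc3)cc2)Oc2cc(OC)cc(OCc3ccccc3)c2C#N)cc1
F4 | step 8 | 2,4-bis(benzyloxy)-6-hydroxybenzonitrile | N#Cc1c(O)cc(OCc2ccccc2)cc1OCc1ccccc1
F5 | step 5 | tert-butyl{[(1R)-1-(4-methoxyphenyl)prop-2-yn-1-yl]oxy}dimethylsilane | COc1ccc([C@@H](C#C)O[Si](C)(C)C(C)(C)C)cc1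
F6 | step 5 | (1S,4S)-1-[4-(benzyloxy)phenyl]-4-[(tert-butyldimethylsilyl)oxy]-4-(4-methoxyphenyl)but-2-yn-1-ol | COc1ccc([C@@H](C#C[C@@H](O)c2ccc(OCc3ccccc3)cc2)O[Si](C)(C)C(C)(C)C)cc1
F7 | step 5 | 2,4-bis(benzyloxy)-6-{[(1S,4S)-1-[4-(benzyloxy)phenyl]-4-[(tert-butyldimethylsilyl)oxy]-4-(4-methoxyphenyl)but-2-yn-1-yl]oxy}benzonitrile | COc1ccc([C@@H](C#C[C@@H](Oc2cc(OCc3ccccc3)cc(OCc3ccccc3)c2C#N)c2ccc(OCc3ccccc3)cc2)O[Si](C)(C)C(C)(C)C)cc1
F8 | step 5 | 2,4-bis(benzyloxy)-6-{[(1S,4S)-1-[4-(benzyloxy)phenyl]-4-hydroxy-4-(4-methoxyphenyl)but-2-yn-1-yl]oxy}benzonitrile | COc1ccc([C@@H](C#C[C@@H](Oc2cc(OCc3ccccc3)cc(OCc3ccccc3)c2C#N)c2ccc(OCc3ccccc3)cc2)O)cc1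
F0 | step 11 | none | none
A1 | alternative 1 | (2R)-5-(benzyloxy)-7-methoxy-2-(4-methoxyphenyl)-2,3-dihydro-4H-chromen-4-one | COc1ccc([C@H]2CC(=O)c3c(OCc4ccccc4)cc(OC)cc3O2)cc1
A2 | alternative 1 | (2R)-5,7-bis(benzyloxy)-2-[4-(benzyloxy)phenyl]-2,3-dihydro-4H-chromen-4-one | O=C1C[C@H](c2ccc(OCc3ccccc3)cc2)Oc2cc(OCc3ccccc3)cc(OCc3ccccc3)c21
A3 | alternative 2 | (2E,3E)-1-[2-(benzyloxy)-6-hydroxy-4-methoxyphenyl]-4-[2,4-bis(benzyloxy)-6-hydroxyphenyl]-3-[4-(benzyloxy)benzylidene]-2-(4-methoxybenzylidene)butane-1,4-dione | COc1ccc(/C=C(/C(=O)c2c(O)cc(OC)cc2OCc2ccccc2)\C(=C/c2ccc(OCc3ccccc3)cc2)C(=O)c2c(O)cc(OCc3ccccc3)cc2OCc2ccccc2)cc1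
A4 | alternative 3 | 5-(benzyloxy)-3-{5,7-bis(benzyloxy)-2-[4-(benzyloxy)phenyl]-4-oxo-4H-chromen-3-yl}-7-methoxy-2-(4-methoxyphenyl)-4H-chromen-4-one | COc1ccc(-c2oc3cc(OC)cc(OCc4ccccc4)c3c(=O)c2-c2c(-c3ccc(OCc4ccccc4)cc3)oc3cc(OCc4ccccc4)cc(OCc4ccccc4)c3c2=O)cc1
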